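The readings were computed for substances that don't exist; the scatter is artificial.

Plan on charging more reagent in the second phase if this flask has to give more target, and leave the transfer as it is.

| flask | starting material | reagent in the second phase | remark | time | volume of the second phase over the first |
|---|---|---|---|---|---|
| Friday's | 0.67 M | 1.5 M | run made earlier |  |  |
| Sunday's | 1.5 M | 1.5 M | run made earlier |  |  |
| flask | 1.0 M | 1.50 M |  | 8.0 h | 1.0 |

- in the second phase: reagent in the second phase; everything else is in the first
- charges count per volume of the first phase; a concentration in a rate is the amount of a species over the volume of its own phase; every rate counts per litre of the first phase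
- what may be going on: starting material + reagent in the reaction phase -> target; reagent in the reaction phase + target -> over-reacted product; reagent in the reaction phase <-> dormant form; reagent in the reaction phase <-> reagent in the second phase
- the earlier runs hold the two phases in the same ratio of volumes as the flask asked about

- west: doubling the transfer coefficient of the reagent in the second phase, all else as stated
- east: doubling the amount of reagent in the second phase, all else as stated

| run | time / h | target / % |
|---|---|---|
| Friday's | 1.00 | 0.4 |
| Friday's | 2.50 | 0.8 |
| Friday's | 3.00 | 0.9 |
| Friday's | 5.00 | 2.8 |
| Friday's | 6.00 | 3.6 |
| Friday's | 8.00 | 5.5 |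
| Sunday's | 0.417 | 0 |
| Sunday's | 1.33 | 0.6 |
| Sunday's | 2.50 | 1.0 |
| Sunday's | 3.00 | 1.0 |
| Sunday's | 5.00 | 2.3 |
| Sunday's | 6.00 | 3.2 |
| Sunday's | 8.00 | 4.7 |

(standard deviation of a reading: 0.3 percentage points)

* how much target there is at 8.0 h, in percent of the starting material charged
* the change that raises the amount of target at 8.0 h, in percent of the starting material charged most ("none" if none brings more than 2 percentage points) (west / east / none)
* amount of target at 8.0 h, in percent of the starting material charged, after east

Friday's and Sunday's readings at 8.0 h are 5.5% and 4.7%. They lie 0.8 percentage points apart, with a scatter of 0.3 points per reading, although c(starting material) rose 2.24-fold. So I read the target's formation as first order in starting material, and I pool the two readings.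

Now count turnovers of the reagent: Sunday's target corresponds to 4.70% of the reagent charged, so I treat that charge as barely consumed. Neither run varied it, so proportionality to it is my assumption. I carry the reagent yield, the fraction of starting material present as target at 8.0 h per molar of c(reagent in the second phase) charged: 0.0340 L mol⁻¹.

That gives 5.10% for this flask and 10.2% after east. The forecast says 5.1%, chooses east, and gives 9.7% after it, reasoning that “the system is nearly linear in the second-phase reagent”. Its figure after east is lower than mine.

The flask gives 4.88%, and east raises it most, to 8.78%.

    starting material + reagent in the reaction phase → target (k = 1.10 × 10⁻⁵ L mol⁻¹ s⁻¹)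
    reagent in the reaction phase + target → over-reacted product (k = 3.20 × 10⁻⁵ L mol⁻¹ s⁻¹)
    reagent in the reaction phase ⇌ dormant form (K = 2.20, k = 7.10 × 10⁻⁶ s⁻¹)
    reagent in the reaction phase ⇌ reagent in the second phase, rate k4*([reagent in the reaction phase] - [reagent in the second phase]/K4) per volume of the first phase (partition coefficient = 2.40, kL = 3.30 × 10⁻⁵ s⁻¹)

At 8.00 h this flask still holds 76.7% of its reagent in the second phase. Its reagent yield comes to 0.0325 L mol⁻¹, and the flask after east comes to 0.0293 L mol⁻¹.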